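**Plan**

1. Retrosynthetic cuts (furo[3,4-c]furan-1-one numbering: C1 carbonyl, O2, C3 syringyl carbon, C3a, C4 methylene, O5, C6 guaiacyl carbon, C6a): first the phenol silyl ether; then the C3–aryl bond, giving 2,6-dimethoxyphenol and a bicyclic C3-acetoxy lactone; then the O2–C3 lactol bond, with C3 traced back to a vinyl group on a 2-aryl-4-vinyltetrahydrofuran-3-carboxylic acid; then the O5–C6 ether bond and the C6–C6a aldol bond, giving (S)-4-vinylbutyrolactone and O-silyl vanillin; last the C3a–vinyl bond, giving furan-2(5H)-one.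
2. Forward order of rings: a butyrolactone (C1, C6a, C3a, C4) serves first as stereochemical template; acid switches it into the tetrahydrofuran ring (O5–C6 closure); ozonolysis then unveils C3 as an aldehyde next to the cis carboxylic acid, which closes the final γ-lactone as its lactol; the syringyl ring is joined last.
3. Stereochemistry: C3a from Rh/(S)-BINAP conjugate vinylation; C6a from the aldol anti to the vinyl group; C6 from SN1 ring closure trans to the C6a carboxyl; C3 from convex-face attack in the key step.
4. Enabling feature: C3 is an acylal-level carbon (bonded to lactone O2 and ring-fusion C3a) in a cis-fused 3,7-dioxabicyclo[3.3.0]octan-2-one, so it ionises to an acyloxocarbenium ion open only on its convex face. The carbon to be joined is C4 of 2,6-dimethoxyphenol, para to the free OH and the only unhindered activated position, so the unprotected phenol is attached by direct C–H substitution.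

Key step: step 7

Remark (assumption): the sense of induction of (S)-BINAP in step 2 is assigned by analogy with Rh-catalysed 1,4-additions to cyclic enones; if the opposite enantiomer forms, (R)-BINAP is used.

**Step 1**
Reactants: 1 vanillin
Product: 2 3-methoxy-4-[(triisopropylsilyl)oxy]benzaldehyde
Conditions: TIPSCl, imidazole, DMF, 0 °C → rt
Reagents that add atoms: triisopropylsilyl chloride, CC(C)[Si](Cl)(C(C)C)C(C)C
Why: Imidazole-promoted O-silylation of the phenol gives an aryl silyl ether that should survive the enolate, acid, ozone and Lewis acid used later and that comes off with fluoride.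

**Step 2**
Reactants: 3 furan-2(5H)-one; 4 potassium vinyltrifluoroborate
Product: 5 (S)-4-vinyldihydrofuran-2(3H)-one
Conditions: [Rh(cod)2]BF4 (3 mol%), (S)-BINAP (3.3 mol%), toluene/H2O (10:1), 100 °C
Reagents that add atoms: none
Why: Rh(I)/BINAP-catalysed asymmetric 1,4-addition (Hayashi–Miyaura type) delivers the vinyl group to one enantioface of the butenolide and the Rh enolate is protonated by water, which should set C4 as S.

**Step 3**
Reactants: 5 (S)-4-vinyldihydrofuran-2(3H)-one; 2 3-methoxy-4-[(triisopropylsilyl)oxy]benzaldehyde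
Product: 7 (3S,4R)-3-{hydroxy[3-methoxy-4-(triisopropylsilyloxy)phenyl]methyl}-4-vinyldihydrofuran-2(3H)-one (both carbinol epimers), via lithium enolate 6 (not isolated)
Conditions: LiHMDS, THF, −78 °C; then 2, −78 °C; AcOH quench at −78 °C
Reagents that add atoms: none
Why: Aldol addition of the lactone lithium enolate should occur anti to the C4 vinyl group and so set C3 trans to C4, while the carbinol centre forms as a mixture that is erased in step 4.

**Step 4**
Reactants: 7 (3S,4R)-3-{hydroxy[3-methoxy-4-(triisopropylsilyloxy)phenyl]methyl}-4-vinyldihydrofuran-2(3H)-one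
Product: 9 methyl (2S,3S,4R)-2-[3-methoxy-4-(triisopropylsilyloxy)phenyl]-4-vinyltetrahydrofuran-3-carboxylate, via ring-opened hydroxy ester 8 (not isolated)
Conditions: HCl (0.5 M) in MeOH, rt → 40 °C
Reagents that add atoms: methanol, CO
Why: Acid-catalysed methanolysis opens the lactone to hydroxy ester 8 and ionises the electron-rich benzylic alcohol, and the freed primary hydroxyl closes the tetrahydrofuran by SN1 cycloetherification with the aryl group trans to the neighbouring ester, so both carbinol epimers should converge on 2S.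

**Step 5**
Reactants: 9 methyl (2S,3S,4R)-2-[3-methoxy-4-(triisopropylsilyloxy)phenyl]-4-vinyltetrahydrofuran-3-carboxylate
Product: 11 (2S,3S,4R)-2-[3-methoxy-4-(triisopropylsilyloxy)phenyl]-4-vinyltetrahydrofuran-3-carboxylic acid, via trimethylstannyl ester 10 (not isolated)
Conditions: Me3SnOH, 1,2-dichloroethane, 80 °C; 5% aq. HCl wash
Reagents that add atoms: trimethyltin hydroxide, C[Sn](C)(C)O
Why: Trimethyltin hydroxide cleaves the methyl ester under near-neutral conditions through the stannyl ester, which avoids hydroxide that could attack the aryl silyl ether or epimerise C3.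

**Step 6**
Reactants: 11 (2S,3S,4R)-2-[3-methoxy-4-(triisopropylsilyloxy)phenyl]-4-vinyltetrahydrofuran-3-carboxylic acid
Product: 13 (3aR,6S,6aS)-6-[3-methoxy-4-(triisopropylsilyloxy)phenyl]-1-oxotetrahydro-1H,3H-furo[3,4-c]furan-3-yl acetate (both C3 epimers), via lactol 12 (not isolated)
Conditions: O3, CH2Cl2, −78 °C (Sudan III end point); PPh3, −78 °C → rt; then Ac2O, pyridine, DMAP (cat.), 0 °C → rt
Reagents that add atoms: ozone, [O-][O+]=O; acetic anhydride, CC(=O)OC(C)=O
Why: Ozonolysis of the terminal alkene gives the aldehyde, which the cis carboxylic acid should trap at once as the bicyclic lactol (pseudo-acid) before C3a can epimerise, and acetylation turns it into the acylal whose C3 configuration is irrelevant because it becomes planar in step 7.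

**Step 7**
Reactants: 13 (3aR,6S,6aS)-6-[3-methoxy-4-(triisopropylsilyloxy)phenyl]-1-oxotetrahydro-1H,3H-furo[3,4-c]furan-3-yl acetate; 14 2,6-dimethoxyphenol
Product: 16 (3S,3aR,6S,6aS)-3-(4-hydroxy-3,5-dimethoxyphenyl)-6-[3-methoxy-4-(triisopropylsilyloxy)phenyl]tetrahydro-1H,3H-furo[3,4-c]furan-1-one, via acyloxocarbenium ion 15 (not isolated)
Conditions: BF3·OEt2 (1.5 equiv), CH2Cl2, −78 °C; then 14 (1.05 equiv) added slowly, −78 → −40 °C; cold aq. NaHCO3 quench
Reagents that add atoms: none
Why: BF3 ionises the acylal acetate to the bicyclic acyloxocarbenium ion 15, which is attacked by C4 of 2,6-dimethoxyphenol and rearomatises by proton loss; this is a Friedel–Crafts alkylation whose closest known relatives are the Lewis-acid C-arylation of glycosyl acetates by phenols and the arylation of pseudo-acid esters such as 3-acyloxyphthalides. No ring is closed here, since the lactone is already in place and only the C3–aryl bond forms. The new stereocentre C3 is controlled by the cis-fused bicyclo[3.3.0] framework: the arene should add to the planar cation from the convex face (the face of the C3a and C6a hydrogens), placing the aryl group exo (3S), and both C3 epimers of 13 converge on the same cation. Regioselectivity is secured by the phenol itself, because the hydroxyl is the strongest donor, its ortho positions carry methoxy groups, C4 is the only unhindered activated carbon, and any O-alkylation is reversible under the Lewis acid. The step also needs single arylation without re-ionisation of the product lactone or of the C6 benzylic ether, which pre-forming the cation at −78 °C, slow addition of barely more than one equivalent of phenol, a ceiling of −40 °C and a cold quench are meant to secure.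

**Step 8**
Reactants: 16 (3S,3aR,6S,6aS)-3-(4-hydroxy-3,5-dimethoxyphenyl)-6-[3-methoxy-4-(triisopropylsilyloxy)phenyl]tetrahydro-1H,3H-furo[3,4-c]furan-1-one
Product: 17 (3S,3aR,6S,6aS)-3-(4-hydroxy-3,5-dimethoxyphenyl)-6-(4-hydroxy-3-methoxyphenyl)tetrahydro-1H,3H-furo[3,4-c]furan-1-one
Conditions: TBAF, AcOH (1:1), THF, 0 °C
Reagents that add atoms: none
Why: Fluoride cleaves the aryl silyl ether, and the acetic acid buffer keeps both phenols protonated so that the p-hydroxybenzylic lactone and ether should not open through quinone methides.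

**Compound list**

1 | vanillin (4-hydroxy-3-methoxybenzaldehyde) | COc1cc(C=O)ccc1O | starting material
2 | 3-methoxy-4-[(triisopropylsilyl)oxy]benzaldehyde | COc1cc(C=O)ccc1O[Si](C(C)C)(C(C)C)C(C)C | intermediate
3 | furan-2(5H)-one | O=C1OCC=C1 | starting material
4 | potassium vinyltrifluoroborate | C=C[B-](F)(F)F.[K+] | starting material
5 | (S)-4-vinyldihydrofuran-2(3H)-one | C=C[C@H]1COC(=O)C1 | intermediate
6 | lithium enolate of 5 | C=C[C@H]1COC(O[Li])=C1 | intermediate
7 | (3S,4R)-3-{hydroxy[3-methoxy-4-(triisopropylsilyloxy)phenyl]methyl}-4-vinyldihydrofuran-2(3H)-one (carbinol epimers) | C=C[C@H]1COC(=O)[C@@H]1C(O)c1ccc(O[Si](C(C)C)(C(C)C)C(C)C)c(OC)c1 | intermediate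
8 | methyl (2S,3R)-2-{hydroxy[3-methoxy-4-(triisopropylsilyloxy)phenyl]methyl}-3-(hydroxymethyl)pent-4-enoate (carbinol epimers) | C=C[C@@H](CO)[C@H](C(=O)OC)C(O)c1ccc(O[Si](C(C)C)(C(C)C)C(C)C)c(OC)c1 | intermediate
9 | methyl (2S,3S,4R)-2-[3-methoxy-4-(triisopropylsilyloxy)phenyl]-4-vinyltetrahydrofuran-3-carboxylate | COc1cc([C@H]2OC[C@H](C=C)[C@@H]2C(=O)OC)ccc1O[Si](C(C)C)(C(C)C)C(C)C | intermediate
10 | trimethylstannyl (2S,3S,4R)-2-[3-methoxy-4-(triisopropylsilyloxy)phenyl]-4-vinyltetrahydrofuran-3-carboxylate | COc1cc([C@H]2OC[C@H](C=C)[C@@H]2C(=O)O[Sn](C)(C)C)ccc1O[Si](C(C)C)(C(C)C)C(C)C | intermediate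
11 | (2S,3S,4R)-2-[3-methoxy-4-(triisopropylsilyloxy)phenyl]-4-vinyltetrahydrofuran-3-carboxylic acid | COc1cc([C@H]2OC[C@H](C=C)[C@@H]2C(=O)O)ccc1O[Si](C(C)C)(C(C)C)C(C)C | intermediate
12 | (3aR,6S,6aS)-3-hydroxy-6-[3-methoxy-4-(triisopropylsilyloxy)phenyl]tetrahydro-1H,3H-furo[3,4-c]furan-1-one (C3 epimers) | COc1cc([C@H]2OC[C@H]3[C@@H]2C(=O)OC3O)ccc1O[Si](C(C)C)(C(C)C)C(C)C | intermediate
13 | (3aR,6S,6aS)-6-[3-methoxy-4-(triisopropylsilyloxy)phenyl]-1-oxotetrahydro-1H,3H-furo[3,4-c]furan-3-yl acetate (C3 epimers) | COc1cc([C@H]2OC[C@H]3[C@@H]2C(=O)OC3OC(C)=O)ccc1O[Si](C(C)C)(C(C)C)C(C)C | intermediate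
14 | 2,6-dimethoxyphenol | COc1cccc(OC)c1O | starting material
15 | (3aR,6S,6aS)-bicyclic acyloxocarbenium ion (C3=O2+) derived from 13 | COc1cc([C@H]2OC[C@H]3[C@@H]2C(=O)[O+]=C3)ccc1O[Si](C(C)C)(C(C)C)C(C)C | intermediate
16 | (3S,3aR,6S,6aS)-3-(4-hydroxy-3,5-dimethoxyphenyl)-6-[3-methoxy-4-(triisopropylsilyloxy)phenyl]tetrahydro-1H,3H-furo[3,4-c]furan-1-one | COc1cc([C@H]2OC[C@H]3[C@@H]2C(=O)O[C@@H]3c2cc(OC)c(O)c(OC)c2)ccc1O[Si](C(C)C)(C(C)C)C(C)C | intermediate
17 | (3S,3aR,6S,6aS)-3-(4-hydroxy-3,5-dimethoxyphenyl)-6-(4-hydroxy-3-methoxyphenyl)tetrahydro-1H,3H-furo[3,4-c]furan-1-one | COc1cc([C@H]2OC[C@H]3[C@@H]2C(=O)O[C@@H]3c2cc(OC)c(O)c(OC)c2)ccc1O | target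

**Step count**

Total: 8 steps. Longest linear sequence: 7 steps (3 → 5 → 7 → 9 → 11 → 13 → 16 → 17); step 1 is a one-step side branch.

**Steps most likely to fail**

Step 7. The newly formed p-hydroxybenzylic lactone, or the C6 benzylic ether, may re-ionise under the Lewis acid and lead to a second arylation or ring opening; alternatively the acylal may ionise too slowly at low temperature. The fallback sets out from lactol 12, isolated by leaving out the acetylation in step 6. As its sodium carboxylate (NaHCO3, dioxane/H2O) the lactol opens to the free aldehyde. Rh(I)-catalysed 1,2-addition of commercial 4-hydroxy-3,5-dimethoxyphenylboronic acid pinacol ester ([Rh(cod)Cl]2, 60 °C; a chiral diene ligand can be screened for matched induction) should then give (2S,3S,4R)-4-[hydroxy(4-hydroxy-3,5-dimethoxyphenyl)methyl]-2-[3-methoxy-4-(triisopropylsilyloxy)phenyl]tetrahydrofuran-3-carboxylic acid F1. Acidification to pH 3 lactonises it, and after chromatographic removal of the C3 epimer the route is rejoined at 16. This fallback has no convex-face control at C3, so it is the weaker option stereochemically.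

Step 4. The benzylic cation may lose the acidic C3 proton (dehydration to the α-arylidene lactone) faster than the lactone opens and the ether closes. The fallback sets out from 7. LiAlH4 (THF, 0 °C) reduces the lactone to (2R,3R)-2-{hydroxy[3-methoxy-4-(triisopropylsilyloxy)phenyl]methyl}-3-vinylbutane-1,4-diol F2. Catalytic camphorsulfonic acid in CH2Cl2 then effects the same SN1 etherification, now without a ring-opening equilibrium or a carbonyl-activated proton beside the cation; only the five-membered ether can form, giving [(2S,3R,4R)-2-[3-methoxy-4-(triisopropylsilyloxy)phenyl]-4-vinyltetrahydrofuran-3-yl]methanol F3. TEMPO/PhI(OAc)2 in MeCN/H2O oxidises the primary alcohol to the acid, and the route is rejoined at 11, so step 5 falls away.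

Step 2. Transmetalation and insertion may be slow with the five-membered lactone, or enantiofacial discrimination may be poor. The fallback sets out from 3. Copper-catalysed conjugate addition of vinylmagnesium bromide (CuI, TMSCl, THF, −78 °C) should give racemic 4-vinyldihydrofuran-2(3H)-one F4. Aminolysis with (S)-1-phenylethylamine (AlMe3, toluene) gives diastereomeric hydroxy amides, from which (S)-3-(hydroxymethyl)-N-[(S)-1-phenylethyl]pent-4-enamide F5 is separated by crystallisation or chromatography. Hydrolysis with relactonisation (2 M HCl, dioxane, reflux) returns the route at 5.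

**Further compounds**

F1 | step 7 | (2S,3S,4R)-4-[hydroxy(4-hydroxy-3,5-dimethoxyphenyl)methyl]-2-[3-methoxy-4-(triisopropylsilyloxy)phenyl]tetrahydrofuran-3-carboxylic acid | COc1cc([C@H]2OC[C@H](C(O)c3cc(OC)c(O)c(OC)c3)[C@@H]2C(=O)O)ccc1O[Si](C(C)C)(C(C)C)C(C)C
F2 | step 4 | (2R,3R)-2-{hydroxy[3-methoxy-4-(triisopropylsilyloxy)phenyl]methyl}-3-vinylbutane-1,4-diol | C=C[C@@H](CO)[C@H](CO)C(O)c1ccc(O[Si](C(C)C)(C(C)C)C(C)C)c(OC)c1
F3 | step 4 | [(2S,3R,4R)-2-[3-methoxy-4-(triisopropylsilyloxy)phenyl]-4-vinyltetrahydrofuran-3-yl]methanol | COc1cc([C@H]2OC[C@H](C=C)[C@@H]2CO)ccc1O[Si](C(C)C)(C(C)C)C(C)C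
F4 | step 2 | racemic 4-vinyldihydrofuran-2(3H)-one | C=CC1COC(=O)C1
F5 | step 2 | (S)-3-(hydroxymethyl)-N-[(S)-1-phenylethyl]pent-4-enamide | C=C[C@@H](CO)CC(=O)N[C@@H](C)c1ccccc1
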